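I read this flask at 25 min and at 15 d, and these two times lie on different stretches of one curve: the ratio [X]/[Q] against time.

all flasks: L 4.9 mM
- north-west: Z 0.25 M; J 0.60 mM; run made earlier
- south-west: Z 0.25 M; J 0.90 mM; run made earlier
- east: Z 0.12 M; J 1.2 mM; run made earlier
- flask: Z 0.25 M; J 1.2 mM; time 15 d

| run | time / d | X / % | Q / % | Z / % |
|---|---|---|---|---|
| north-west | 1.25 | 24 | 19 | 32 |
| north-west | 3.00 | 37 | 36 | 16 |
| north-west | 6.00 | 45 | 49 | 4 |
| north-west | 15.0 | 48 | 49 | 0 |
| south-west | 2.08 | 38 | 36 | 16 |
| south-west | 5.00 | 48 | 47 | 3 |
| south-west | 10.0 | 53 | 46 | 0 |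
| south-west | 15.0 | 51 | 50 | 0 |
| east | 1.25 | 37 | 32 | 18 |
| east | 3.00 | 51 | 46 | 4 |
| east | 6.00 | 55 | 46 | 0 |
| east | 15.0 | 53 | 49 | 1 |

(each reading ± 1.5 percentage points)

- ratio of X to Q at 25 min
- ratio of X to Q at 15 d

- what was read earlier has a scatter of 1.5 percentage points, one standard deviation

The north-west run is short by 25.0% of its Z at 1.25 d, and the gap closes later, so something unseen stands on the way to a product. The ratio also falls with time. So I take X as made from Z by J, the unseen intermediate as made from Z without J, and Q as made from that intermediate by J. Integrating from the start, X grows with t, the intermediate grows with t, and Q grows with t squared. The early ratio is therefore a constant over t, and in my scheme [J] and [Z] cancel from it.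

I write the ratio as a level plus that constant over t. Two readings then give the constant: the product of their times, times the fall in ratio, over the time between them. The three runs give 0.504 d, 0.122 d and 0.102 d, with mean 0.243 d. This mean is my lag time, the ratio times the time at the start, and it is rough.

The east run has the J of this flask but half of its Z, and its last two readings give a level of 1.14. So my curve for this flask falls steeply from 15.1 at 25 min, has its knee near 0.213 d, and runs into 1.14 by 15 d.

The forecast gives 1.3 and 1.12, and says “25 min is far earlier than any reading”.

The flask gives 29.3 at 25 min and 1.14 at 15 d.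

    J + E → D (k = 0.142 /M/h)
    J + L ⇌ G (K = 480 /M, k = 492 /M/h)
    Z + J → J + X (k = 80.6 /M/h)
    J + E → J + Q (k = 136 /M/h)
    Z ⇌ E (K = 0.722, k = 0.113 /h)

In this flask the ratio times the time at 25 min is 0.509 d, more than my lag time of 0.243 d, and the constants give 0.437 d as twice the constant of the step to X, over the constant of the step to Q times the forward constant of Z to E, with no [J] in it. The time 25 min is far shorter than 0.26 d, the half-life of Z by its forward path to E. The neighbour flask with a quarter of the J reads 29.3 at 25 min, a lag time of 0.509 d.

The runs are simulated for an exercise.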